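**Retrosynthetic overview**
1. The 3'-OH is freed last by hydrogenolysis of a benzyl ether. The three sulfates go onto the only free hydroxyls (O3, O5, O4') of 3'-O-benzylrhamnetin 16, whose O3 comes from epoxidation of the C2=C3 bond of flavone 14.
2. Ring C is opened at O1–C2 to the 2',6'-dihydroxy-4'-methoxychalcone 11; its two ortho hydroxyls are equivalent, so only one flavone can form.
3. The strategy rests on ring A: C5, C7 and C8a all carry oxygen and only O7 is methylated, which is the oxygen pattern of a 4-methoxy-2-pyrone. Ring A is therefore cut at C4a–C8a (Claisen) back to the methanolysis product of pyrone 9 (pyrone C2 = C8a, C4 = C7, C6 = C5, side-chain CH2 = C4a).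
4. Pyrone 9 is cut at C4–C4a into the C6-methyl anion of 4-methoxy-6-methyl-2-pyrone 6 and the cinnamoyl Weinreb amide 5, which comes by olefination from aldehyde 3 (from 3,4-dihydroxybenzaldehyde 1).
5. Order of ring formation: ring B and the pyrone are bought, ring A is formed in step 5, ring C in step 6.

Key step: step 5

Remark on the chemistry (assumption): the sulfate half-esters 17 and 18 are drawn as free acids, as in the target structure; they would be formed and carried as ammonium or sodium salts, and the free-acid form of 18 is released only at the very end by cold cation exchange.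

**Step 1**
Reactants: 1 3,4-dihydroxybenzaldehyde
Product: 2 3-hydroxy-4-(methoxymethoxy)benzaldehyde
Conditions: MOMCl (1.05 equiv), K2CO3 (1.1 equiv), acetone, 0 °C to rt
Reagents that add atoms: chloromethyl methyl ether (MOMCl), COCCl
Why: The 4-OH, para to the formyl group, is the more acidic phenol, so with one equivalent of mild base its phenoxide should form and be alkylated selectively (Williamson-type O-alkylation), leaving the 3-OH free.

**Step 2**
Reactants: 2 3-hydroxy-4-(methoxymethoxy)benzaldehyde
Product: 3 3-(benzyloxy)-4-(methoxymethoxy)benzaldehyde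
Conditions: BnBr, K2CO3, DMF, rt
Reagents that add atoms: benzyl bromide, BrCc1ccccc1
Why: Williamson ether synthesis on the remaining phenol; the MOM acetal and the aldehyde are inert to carbonate and benzyl bromide.

**Step 3**
Reactants: 3 3-(benzyloxy)-4-(methoxymethoxy)benzaldehyde; 4 diethyl {2-[methoxy(methyl)amino]-2-oxoethyl}phosphonate
Product: 5 (2E)-3-[3-(benzyloxy)-4-(methoxymethoxy)phenyl]-N-methoxy-N-methylprop-2-enamide
Conditions: NaH, THF, 0 °C to rt
Reagents that add atoms: none
Why: Horner–Wadsworth–Emmons olefination with a stabilized amide phosphonate, which should give the E-alkene under thermodynamic control and delivers the cinnamoyl unit directly at the Weinreb amide level.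

**Step 4**
Reactants: 6 4-methoxy-6-methyl-2H-pyran-2-one; 5 (2E)-3-[3-(benzyloxy)-4-(methoxymethoxy)phenyl]-N-methoxy-N-methylprop-2-enamide
Product: 9 6-[(3E)-4-[3-(benzyloxy)-4-(methoxymethoxy)phenyl]-2-oxobut-3-en-1-yl]-4-methoxy-2H-pyran-2-one, via lithiated pyrone 7 (not isolated), via tetrahedral lithium alkoxide 8 (not isolated)
Conditions: LiN(i-Pr)2, THF, −78 °C; then 5, −78 to −30 °C; then AcOH
Reagents that add atoms: none
Why: The amide base removes a proton from the C6 methyl to give the extended enolate 7, which adds 1,2 to the Weinreb amide (Claisen-type C-acylation); the N,O-chelated adduct 8 does not collapse before the acidic quench, so neither over-addition nor proton transfer from the acidic product to 7 should interfere.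

**Step 5**
Reactants: 9 6-[(3E)-4-[3-(benzyloxy)-4-(methoxymethoxy)phenyl]-2-oxobut-3-en-1-yl]-4-methoxy-2H-pyran-2-one
Product: 11 (2E)-3-[3-(benzyloxy)-4-(methoxymethoxy)phenyl]-1-(2,6-dihydroxy-4-methoxyphenyl)prop-2-en-1-one, via ring-opened methyl enoate 10 (not isolated)
Conditions: Mg(OMe)2 (excess), MeOH, reflux; then AcOH, 0 °C
Reagents that add atoms: none
Why: Methoxide adds to the lactone carbonyl of 9 (pyrone C2, the future C8a) and the ring opens to the magnesium enolate of the (2E)-3-methoxy-5,7-dioxo enoate 10, in which the ester carbon C8a and the C6 methylene remain cis across the C7=C8 double bond (flavone numbering); attack of methoxide at the methoxy-bearing pyrone carbon is degenerate, so the O7 methyl ether cannot be scrambled. The doubly activated methylene between the two ketones (future C4a), held as the magnesium β-diketonate, then attacks the ester carbonyl in a Claisen (Dieckmann-type) condensation that closes ring A in the 6-exo-trig mode and forms the C4a–C8a bond; loss of methoxide and enolization of the cyclohexenedione give the arene. The closest known reaction type is the base-induced recyclization of 6-(2-oxoalkyl)-4-methoxy-2-pyrones and of 3,5,7-trioxo esters to acylphloroglucinols, the laboratory copy of the chalcone synthase cyclization. No stereocenter is formed, and the (E)-enone is expected to survive because conjugate addition of methoxide is reversible. The selectivity needed is Claisen closure (C4a onto C8a) over aldol closure (C8 onto C4): the enol ether fixed at C7 keeps C8 a vinylic, non-nucleophilic carbon, magnesium chelation localizes the carbanion at C4a, and water-free methoxide keeps C8a at the ester level so that no carboxylate can form. The pyrone ring oxygen ends as one phenol, the lactone carbonyl oxygen as the other and the enol ether as 7-OMe, so the three oxygens of ring A come out differentiated and no phenol has to be methylated selectively later.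

**Step 6**
Reactants: 11 (2E)-3-[3-(benzyloxy)-4-(methoxymethoxy)phenyl]-1-(2,6-dihydroxy-4-methoxyphenyl)prop-2-en-1-one
Product: 13 2-[3-(benzyloxy)-4-(methoxymethoxy)phenyl]-5-hydroxy-7-methoxy-4H-chromen-4-one, via racemic flavanone 12 (not isolated)
Conditions: I2 (10 mol%), DMSO, 120 °C
Reagents that add atoms: none
Why: Iodine–DMSO oxidative cyclization of a 2'-hydroxychalcone: oxa-Michael closure of one of the two equivalent ortho hydroxyls gives flavanone 12 (ring C, O1–C2 bond), iodine dehydrogenates it by α-iodination and loss of HI, and DMSO reoxidizes HI so that only catalytic iodine is present and acid stays low.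

**Step 7**
Reactants: 13 2-[3-(benzyloxy)-4-(methoxymethoxy)phenyl]-5-hydroxy-7-methoxy-4H-chromen-4-one
Product: 14 2-[3-(benzyloxy)-4-(methoxymethoxy)phenyl]-7-methoxy-5-(methoxymethoxy)-4H-chromen-4-one
Conditions: NaH, MOMCl, DMF, 0 °C to rt
Reagents that add atoms: chloromethyl methyl ether (MOMCl), COCCl
Why: Williamson-type O-alkylation of the sodium phenoxide of the chelated 5-OH, which removes the hydrogen bond that deactivates the C2=C3 bond toward electrophilic oxidants, shields ring A in the next step and would also make good any loss of the acetal at O4' under the conditions of step 6.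

**Step 8**
Reactants: 14 2-[3-(benzyloxy)-4-(methoxymethoxy)phenyl]-7-methoxy-5-(methoxymethoxy)-4H-chromen-4-one
Product: 16 2-[3-(benzyloxy)-4-hydroxyphenyl]-3,5-dihydroxy-7-methoxy-4H-chromen-4-one (3'-O-benzylrhamnetin), via racemic flavone 2,3-epoxide 15 (not isolated)
Conditions: dimethyldioxirane (acetone solution), CH2Cl2, 0 °C to rt; then HCl, MeOH, 50 °C
Reagents that add atoms: dimethyldioxirane, CC1(C)OO1
Why: Dioxirane epoxidation of the enol-ether-like C2=C3 bond followed by acid-mediated isomerization of the flavone epoxide to the flavonol (opening at C2 to the oxocarbenium ion, loss of H3; the two transient stereocenters of 15 are destroyed), while the same methanolic HCl cleaves both MOM acetals and leaves the benzyl ether untouched.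

**Step 9**
Reactants: 16 2-[3-(benzyloxy)-4-hydroxyphenyl]-3,5-dihydroxy-7-methoxy-4H-chromen-4-one
Product: 17 3'-O-benzylrhamnetin 3,5,4'-tris(hydrogen sulfate)
Conditions: SO3·NMe3 (excess), Et3N, MeCN, 100 °C (microwave)
Reagents that add atoms: sulfur trioxide–trimethylamine complex, C[N+](C)(C)S(=O)(=O)[O-]
Why: O-Sulfonation of phenolic and enolic hydroxyls with an SO3–amine complex under forcing per-sulfation conditions, where excess reagent, base and heat should also convert the hydrogen-bonded 5-OH, while the benzyl ether keeps O3' unsulfated.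

**Step 10**
Reactants: 17 3'-O-benzylrhamnetin 3,5,4'-tris(hydrogen sulfate)
Product: 18 rhamnetin 3,5,4'-tri-O-sulfate
Conditions: H2 (1 atm), Pd/C, MeOH–H2O, rt; then Dowex 50WX8 (H+ form), 0 °C
Reagents that add atoms: none
Why: Palladium-catalyzed hydrogenolysis of the benzyl aryl ether, a standard last step for benzyl-protected flavonoid sulfates, since aryl sulfate salts are inert to H2 over Pd/C and the C2=C3 bond of the pyranone is not reduced at 1 atm and rt.

**Compound list**
1 | 3,4-dihydroxybenzaldehyde | O=Cc1ccc(O)c(O)c1 | starting material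
2 | 3-hydroxy-4-(methoxymethoxy)benzaldehyde | O=Cc1ccc(OCOC)c(O)c1 | intermediate
3 | 3-(benzyloxy)-4-(methoxymethoxy)benzaldehyde | O=Cc1ccc(OCOC)c(OCc2ccccc2)c1 | intermediate
4 | diethyl {2-[methoxy(methyl)amino]-2-oxoethyl}phosphonate | CCOP(=O)(CC(=O)N(C)OC)OCC | starting material
5 | (2E)-3-[3-(benzyloxy)-4-(methoxymethoxy)phenyl]-N-methoxy-N-methylprop-2-enamide | CON(C)C(=O)/C=C/c1ccc(OCOC)c(OCc2ccccc2)c1 | intermediate
6 | 4-methoxy-6-methyl-2H-pyran-2-one | COc1cc(C)oc(=O)c1 | starting material
7 | (4-methoxy-2-oxo-2H-pyran-6-yl)methyllithium (formed in situ) | [Li]Cc1cc(OC)cc(=O)o1 | intermediate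
8 | racemic lithium alkoxide from 1,2-addition of 7 to the amide carbonyl of 5 (formed in situ) | COc1cc(CC([O-])(N(C)OC)/C=C/c2ccc(OCOC)c(OCc3ccccc3)c2)oc(=O)c1.[Li+] | intermediate
9 | 6-[(3E)-4-[3-(benzyloxy)-4-(methoxymethoxy)phenyl]-2-oxobut-3-en-1-yl]-4-methoxy-2H-pyran-2-one | COc1cc(CC(=O)/C=C/c2ccc(OCOC)c(OCc3ccccc3)c2)oc(=O)c1 | intermediate
10 | methyl (2E,8E)-9-[3-(benzyloxy)-4-(methoxymethoxy)phenyl]-3-methoxy-5,7-dioxonona-2,8-dienoate (formed in situ as its magnesium enolate) | COC(=O)/C=C(/OC)CC(=O)CC(=O)/C=C/c1ccc(OCOC)c(OCc2ccccc2)c1 | intermediate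
11 | (2E)-3-[3-(benzyloxy)-4-(methoxymethoxy)phenyl]-1-(2,6-dihydroxy-4-methoxyphenyl)prop-2-en-1-one | COc1cc(O)c(C(=O)/C=C/c2ccc(OCOC)c(OCc3ccccc3)c2)c(O)c1 | intermediate
12 | racemic 2-[3-(benzyloxy)-4-(methoxymethoxy)phenyl]-5-hydroxy-7-methoxy-2,3-dihydro-4H-chromen-4-one (formed in situ) | COc1cc(O)c2c(c1)OC(c1ccc(OCOC)c(OCc3ccccc3)c1)CC2=O | intermediate
13 | 2-[3-(benzyloxy)-4-(methoxymethoxy)phenyl]-5-hydroxy-7-methoxy-4H-chromen-4-one | COc1cc(O)c2c(=O)cc(-c3ccc(OCOC)c(OCc4ccccc4)c3)oc2c1 | intermediate
14 | 2-[3-(benzyloxy)-4-(methoxymethoxy)phenyl]-7-methoxy-5-(methoxymethoxy)-4H-chromen-4-one | COCOc1cc(OC)cc2oc(-c3ccc(OCOC)c(OCc4ccccc4)c3)cc(=O)c12 | intermediate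
15 | racemic 2,3-epoxide of flavone 14, cis-fused oxirane across C2–C3 (formed in situ) | COCOc1cc(OC)cc2c1C(=O)C1OC1(c1ccc(OCOC)c(OCc3ccccc3)c1)O2 | intermediate
16 | 2-[3-(benzyloxy)-4-hydroxyphenyl]-3,5-dihydroxy-7-methoxy-4H-chromen-4-one (3'-O-benzylrhamnetin) | COc1cc(O)c2c(=O)c(O)c(-c3ccc(O)c(OCc4ccccc4)c3)oc2c1 | intermediate
17 | 3'-O-benzylrhamnetin 3,5,4'-tris(hydrogen sulfate) | COc1cc(OS(=O)(=O)O)c2c(=O)c(OS(=O)(=O)O)c(-c3ccc(OS(=O)(=O)O)c(OCc4ccccc4)c3)oc2c1 | intermediate
18 | rhamnetin 3,5,4'-tri-O-sulfate | COc1cc(OS(=O)(=O)O)c2c(=O)c(OS(=O)(=O)O)c(-c3ccc(OS(=O)(=O)O)c(O)c3)oc2c1 | target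

**Step count**
Total: 10 steps. Longest linear sequence: 10 steps (from 1 to 18); pyrone 6 and phosphonate 4 are bought and enter without steps of their own.

**Steps most likely to fail**

Risk 1, step 5 (ring opening and Claisen recyclization). The lactone may fail to open because the side-chain methylene is deprotonated first and the extended enolate deactivates the pyrone. The opened chain may also close the wrong way, by aldol condensation of C8 onto C4 or by attack of the diketone enol oxygen on C7 to give a 4-pyranone. The fallback builds the chalcone from a preformed ring A and sets out from aldehyde 3. Commercial 1-(2,6-dihydroxy-4-methoxyphenyl)ethan-1-one (CC(=O)c1c(O)cc(OC)cc1O) would be mono-protected with MOMCl and i-Pr2NEt in CH2Cl2, the second hydroxyl staying chelated to the ketone, to give 1-[2-hydroxy-4-methoxy-6-(methoxymethoxy)phenyl]ethan-1-one F1. Claisen–Schmidt condensation of F1 with 3 (KOH, EtOH, rt) should give (2E)-3-[3-(benzyloxy)-4-(methoxymethoxy)phenyl]-1-[2-hydroxy-4-methoxy-6-(methoxymethoxy)phenyl]prop-2-en-1-one F2. Iodine–DMSO cyclization of F2 under the conditions of step 6 then closes ring C, and the fallback comes back to the route at flavone 14.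

Risk 2, step 9 (tris-sulfation). Sulfation may stop at the hydrogen-bonded 5-OH and leave a mixture of di- and tri-sulfate salts that is hard to separate. The fallback sets out from 16 and uses protected sulfate diesters. 2,2,2-Trichloroethyl chlorosulfate (ClS(=O)(=O)OCC(Cl)(Cl)Cl) with DMAP and Et3N in THF behaves like a sulfonyl chloride, a reagent class known to acylate the 5-OH of flavones, and should give the neutral 3'-O-benzylrhamnetin 3,5,4'-tris(2,2,2-trichloroethyl sulfate) F3. F3 can be chromatographed on silica, so under-sulfated material can be removed and resubmitted. Transfer hydrogenolysis (Pd/C, HCO2NH4, MeOH, rt) then removes the three trichloroethyl groups and the benzyl ether in one operation, and the fallback comes back to the route at 18.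

Risk 3, step 4 (acylation of the pyrone anion). The delocalized anion may add in a conjugate sense to the cinnamoyl amide, or may add so slowly to the weakly electrophilic amide carbonyl that it decomposes on warming. The fallback sets out from aldehyde 3 and pyrone 6 and replaces acylation by aldol addition and oxidation. Wittig olefination of 3 with (triphenylphosphoranylidene)acetaldehyde (O=CC=P(c1ccccc1)(c1ccccc1)c1ccccc1) in toluene at 80 °C should give (2E)-3-[3-(benzyloxy)-4-(methoxymethoxy)phenyl]prop-2-enal F4. Addition of the lithiated pyrone 7 to this more electrophilic, 1,2-selective aldehyde at −78 °C should give racemic 6-[(3E)-4-[3-(benzyloxy)-4-(methoxymethoxy)phenyl]-2-hydroxybut-3-en-1-yl]-4-methoxy-2H-pyran-2-one F5. Oxidation of the allylic alcohol with MnO2 in CH2Cl2 then gives the ketone, and the fallback comes back to the route at 9.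

**Further compounds**
F1 | step 5 | 1-[2-hydroxy-4-methoxy-6-(methoxymethoxy)phenyl]ethan-1-one | CC(=O)c1c(O)cc(OC)cc1OCOC
F2 | step 5 | (2E)-3-[3-(benzyloxy)-4-(methoxymethoxy)phenyl]-1-[2-hydroxy-4-methoxy-6-(methoxymethoxy)phenyl]prop-2-en-1-one | COCOc1cc(OC)cc(O)c1C(=O)/C=C/c1ccc(OCOC)c(OCc2ccccc2)c1
F3 | step 9 | 3'-O-benzylrhamnetin 3,5,4'-tris(2,2,2-trichloroethyl sulfate) | COc1cc(OS(=O)(=O)OCC(Cl)(Cl)Cl)c2c(=O)c(OS(=O)(=O)OCC(Cl)(Cl)Cl)c(-c3ccc(OS(=O)(=O)OCC(Cl)(Cl)Cl)c(OCc4ccccc4)c3)oc2c1
F4 | step 4 | (2E)-3-[3-(benzyloxy)-4-(methoxymethoxy)phenyl]prop-2-enal | O=C/C=C/c1ccc(OCOC)c(OCc2ccccc2)c1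
F5 | step 4 | racemic 6-[(3E)-4-[3-(benzyloxy)-4-(methoxymethoxy)phenyl]-2-hydroxybut-3-en-1-yl]-4-methoxy-2H-pyran-2-one | COc1cc(CC(O)/C=C/c2ccc(OCOC)c(OCc3ccccc3)c2)oc(=O)c1
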